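## Analysis of the target

Compound 12, methyl 2-(3-bromo-12H-pyrido[1,2-a:3,4-b']diindol-13-yl)-2-oxoacetate, is a flat, fully aromatic pentacycle. Ring A (benzo ring, C7b to C11a) and ring B (the pyrrole holding N12–H, C12a and C7a) form one indole. Ring E (benzo ring, C1 to C4a and C13a, bromine on C3) and ring D (the pyrrole holding N5, C12b and C13) form a second indole. Ring C (N5, C6, C7, C7a, C12a, C12b) joins the two through the biaryl bond C12a–C12b and the bridge N5–C6=C7–C7a, so rings C and D together are an indolizine-type unit. There is no stereocenter; every problem is one of regiochemistry and chemoselectivity. The sensitive groups are: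
- the α-keto ester on C13, an electrophile that condenses with primary amines and is cleaved by hydroxide or alkoxide;
- the aryl bromide, exposed to zerovalent palladium, hydrogenolysis and halogen–metal exchange;
- the free N12–H and the electron-rich core, which is easily over-oxidised.

The difficulty is to assemble the 2,2'-linked bis-indole with its two-carbon bridge while bromine stays at one defined position and the glyoxylate does not interfere. The route rests on the bond C7a–C7b, which ties ring A to the carbon β to N12. With ring C at the 6,7-dihydro level and C12a as a ketone carbon, C7a is the only enolisable α-position, because the other neighbour, C12b, is an aromatic carbon of ring D. A 2-iodophenyl ketimine can therefore present C7a as an enamine carbon for arylation, and that arylation creates ring B.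

## Retrosynthetic reasoning

Atom locants C1 to C13a are those of the target skeleton and are used for every intermediate; systematic names keep their own locants (C9, C8, C9a and C10 of the tricyclic ketone 5 are C12a, C7a, C12b and C13 of the target).

**12 to 11.** The ketone oxygen of the side chain is removed, leading back to the acetate 11, methyl 2-(3-bromo-12H-pyrido[1,2-a:3,4-b']diindol-13-yl)acetate. A glyoxylate ketone would compete with the ring C ketone for the aniline and would not tolerate the Lewis acid and base steps, whereas a CH2CO2Me arm is inert. Forward, a methylene flanked by an ester and by C13, the most electron-rich carbon of the nucleus, has to be oxidised to C=O without touching the core or the C–Br bond.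

**11 to 10.** The C6=C7 double bond is saturated, giving the dihydro compound 10, methyl 2-(3-bromo-7,12-dihydro-6H-pyrido[1,2-a:3,4-b']diindol-13-yl)acetate. Only at this oxidation level can C7a be traced back to the α-methylene of a ketone. Forward, a dehydrogenation is needed; it is pulled by the formation of the indolizine-type 10π unit of rings C and D.

**10 to 7.** The bond C7a–C7b is cut, which opens ring B and leads to the ketimine 7, methyl 2-{(9E)-3-bromo-9-[(2-iodophenyl)imino]-6,7,8,9-tetrahydropyrido[1,2-a]indol-10-yl}acetate. This cut leaves ring A as a plain ortho-iodo aniline unit and rings C, D and E as a tricyclic ketone, so that every remaining bond is a C–N or acyl bond of standard type. A cut at N12–C11a instead would demand a pre-formed α-aryl ketone. Forward, the enamine tautomer 8 must be arylated at C7a by palladium that has inserted into the C–I bond; the 3H-indole 9 formed first tautomerises to 10. The step has to choose C–I over C–Br.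

**7 to 5 and 6.** The C=N bond is cut to the ketone 5, methyl 2-(3-bromo-9-oxo-6,7,8,9-tetrahydropyrido[1,2-a]indol-10-yl)acetate, and 2-iodoaniline 6. Forward, a hindered, vinylogous-amide-type ketone must be condensed with a weakly nucleophilic aniline, which calls for an oxophilic Lewis acid as water acceptor.

**5 to 4.** The acyl–aryl bond C12a–C12b is cut, giving the acid 4, 4-[6-bromo-3-(2-methoxy-2-oxoethyl)-1H-indol-1-yl]butanoic acid. Forward, this is a Friedel–Crafts acylation at the indole 2-position; it is the only free nucleophilic site of ring D because the 3-position carries the acetate arm, and a six-membered ring is closed.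

**4 to 3 to 1 and 2.** The acid comes from the tert-butyl ester 3, tert-butyl 4-[6-bromo-3-(2-methoxy-2-oxoethyl)-1H-indol-1-yl]butanoate. The bond N5–C6 is then cut to the indole 1, methyl 2-(6-bromo-1H-indol-3-yl)acetate, and the bromide 2, tert-butyl 4-bromobutanoate. The tert-butyl/methyl pair allows one ester to be released by acid alone. The bromine position and the C13 carbon arm are both bought with 1, so no regiochemical question about bromine arises anywhere.

## Alternatives that were turned down

**Alternative 1:** Ring C is built as the pyridine ring of a β-carboline by cutting N5–C6.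
- Forward key step: the O-methyl oxime A2, 2-(4-bromo-2-fluorophenyl)-1-(3-ethenyl-1H-indol-2-yl)ethan-1-one O-methyl oxime, is heated. Its 1-azatriene (vinyl group, indole C2=C3 bond, C=N) closes in a 6π-azaelectrocyclisation, and loss of methanol aromatises ring C to A1, 1-(4-bromo-2-fluorobenzyl)-9H-pyrido[3,4-b]indole.
- Completion: ring D would be closed by N5 displacing fluoride (bond N5–C4a) to give A3, 3-bromo-12H-pyrido[1,2-a:3,4-b']diindole, and the glyoxylate would go onto C13 last by electrophilic oxalylation.
- For: the final acylation is an electrophilic substitution at the most nucleophilic carbon of A3, which is a cleaner way to the keto ester than oxidising a methylene. Ring C arrives aromatic, so no dehydrogenation is needed. On both points this plan is stronger than the chosen one.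
- Against: the fluoride to be displaced is not activated, since bromine is meta to it and the benzylic CH2 is no acceptor, so ring D closure would need forcing conditions. A metal-catalysed N-arylation is ruled out because it would attack C–Br. A2 needs an indole bearing both a 2-arylacetyl and a 3-vinyl group, which takes several protected steps.
- Comparison: the chosen route pays with two late oxidations, but all its ring closures are of dependable type and bromine is never next to a displacement reaction.

**Alternative 2:** Ring D and the keto ester are made together by cutting N5–C12b and C13–C(=O).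
- Forward key step: the alkynyl oxamate A5, methyl 2-[{5-bromo-2-[(1H-indol-2-yl)ethynyl]phenyl}(2,2-dimethoxyethyl)amino]-2-oxoacetate, is treated with PtCl2. The metal activates the alkyne, the oxamate nitrogen adds 5-endo-dig to the carbon that becomes C12b, and the methoxalyl group shifts from N5 to C13. The product is A4, methyl 2-[6-bromo-1-(2,2-dimethoxyethyl)-2-(1H-indol-2-yl)-1H-indol-3-yl]-2-oxoacetate.
- Completion: acid would unmask the acetal and close ring C by attack of C7a (bond C7–C7a), giving the target with C6=C7 in place.
- For: this is the most convergent plan, with no change of oxidation level at the end. In step count and redox economy it is stronger than the chosen route.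
- Against: the nucleophile is a weakly basic oxamate nitrogen. The migrating group is a methoxalyl unit, whose 1,3-shift is less secure than that of simple acyl groups and which can be lost instead. The dimethyl acetal must survive a Lewis-acidic metal halide at elevated temperature. A5 needs a Sonogashira coupling that discriminates two halogens and uses a sensitive 2-ethynylindole. The last ring closure could take N12 instead of C7a, since both give six-membered rings.
- Comparison: the chosen route is about two steps longer but concentrates its risk in one step, whose single selectivity question has a clear mechanistic answer.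

**Alternative 3:** Ring D is closed by cutting C13–C13a.
- Forward key step: the enaminone A7, methyl (3E)-3-[2-(3-bromophenyl)-2,3,4,9-tetrahydro-1H-pyrido[3,4-b]indol-1-ylidene]-2-oxopropanoate, is cyclised with Pd(OAc)2 and Cu(OAc)2. The enaminone α-carbon is palladated, an ortho C–H bond of the N-aryl ring is activated, and reductive elimination gives A6, methyl 2-(3-bromo-7,12-dihydro-6H-pyrido[1,2-a:3,4-b']diindol-13-yl)-2-oxoacetate. Cu(OAc)2 returns zerovalent palladium to the divalent state.
- Completion: one dehydrogenation of C6–C7.
- For: the glyoxylate is present throughout as the enaminone acyl group, no halide is needed for the closure, and only one step follows the key step against two in the chosen route.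
- Against: the 3-bromophenyl ring has two different ortho C–H bonds. Coupling para to bromine gives the wanted 3-bromo skeleton and coupling ortho to bromine gives the 1-bromo isomer, with only a steric bias between them. Every turnover passes through zerovalent palladium at high temperature next to a C–Br bond. A7 needs its own multi-step construction.
- Comparison: the chosen route takes the bromine position from the purchased indole and lets palladium insert into a C–I bond placed exactly where the new bond is wanted.

Key step: step 5

Assumption: ketimine 7 is drawn as the E isomer (aryl group on the side of C8); the C=N geometry is mobile and has no bearing on step 5, which runs through the enamine.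

## Route

**Step 1**
Reactants: 1 methyl 2-(6-bromo-1H-indol-3-yl)acetate; 2 tert-butyl 4-bromobutanoate
Product: 3 tert-butyl 4-[6-bromo-3-(2-methoxy-2-oxoethyl)-1H-indol-1-yl]butanoate
Conditions: Cs2CO3, DMF, 60 °C
Reagents that add atoms: none
Why: SN2 N-alkylation of the indole anion; N–H is the most acidic site, the 3-position is blocked, and carbonate is too weak to enolise either ester, so C-alkylation and cyclopropane formation from 2 are not expected.

**Step 2**
Reactants: 3 tert-butyl 4-[6-bromo-3-(2-methoxy-2-oxoethyl)-1H-indol-1-yl]butanoate
Product: 4 4-[6-bromo-3-(2-methoxy-2-oxoethyl)-1H-indol-1-yl]butanoic acid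
Conditions: TFA, anisole, CH2Cl2, 0 °C to rt
Reagents that add atoms: none
Why: Acidolysis of the tert-butyl ester by alkyl–oxygen cleavage releases isobutene, a path closed to the methyl ester, which stays intact; anisole intercepts stray tert-butyl cation before it can alkylate the indole.

**Step 3**
Reactants: 4 4-[6-bromo-3-(2-methoxy-2-oxoethyl)-1H-indol-1-yl]butanoic acid
Product: 5 methyl 2-(3-bromo-9-oxo-6,7,8,9-tetrahydropyrido[1,2-a]indol-10-yl)acetate
Conditions: Eaton's reagent (P2O5 in MeSO3H), 50 °C
Reagents that add atoms: none
Why: Intramolecular Friedel–Crafts acylation; the activated acid attacks the indole 2-position, the only free nucleophilic carbon of ring D, and closes an unstrained six-membered ring with the ketone at the future C12a. The water is taken up by P2O5, and the methyl ester and the aryl bromide are inert at this temperature.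

**Step 4**
Reactants: 5 methyl 2-(3-bromo-9-oxo-6,7,8,9-tetrahydropyrido[1,2-a]indol-10-yl)acetate; 6 2-iodoaniline
Product: 7 methyl 2-{(9E)-3-bromo-9-[(2-iodophenyl)imino]-6,7,8,9-tetrahydropyrido[1,2-a]indol-10-yl}acetate
Conditions: TiCl4 (0.6 equiv.), Et3N, toluene, 0 °C then 90 °C; 6 and TiCl4 premixed before 5 is added
Reagents that add atoms: none
Why: TiCl4-mediated ketimine condensation; the titanium anilide adds to the hindered, deactivated ketone and the oxygen is removed irreversibly as TiO2. Forming the anilide first keeps free TiCl4/Et3N from enolising the methyl ester.

**Step 5**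
Reactants: 7 methyl 2-{(9E)-3-bromo-9-[(2-iodophenyl)imino]-6,7,8,9-tetrahydropyrido[1,2-a]indol-10-yl}acetate
Product: 10 methyl 2-(3-bromo-7,12-dihydro-6H-pyrido[1,2-a:3,4-b']diindol-13-yl)acetate, via enamine tautomer 8 (not isolated), via 3H-indole tautomer 9 (not isolated)
Conditions: Pd(OAc)2 (10 mol %), DABCO, degassed DMF, 100 °C
Reagents that add atoms: none
Why: Under the basic conditions 7 equilibrates with its secondary enamine 8, whose C=C can only lie between C12a and C7a because the other α-position, C12b, is an aromatic carbon of ring D. Zerovalent palladium, formed in the flask from Pd(OAc)2, inserts into the C–I bond, and the aryl palladium iodide is captured by the nucleophilic enamine carbon C7a, by C-palladation to a six-membered azapalladacycle and C–C reductive elimination or by migratory insertion. Both paths lead to the 3H-indole 9, which tautomerises to the aromatic indole 10. The closest known reaction type is the palladium-catalysed annulation of enolisable ketones with 2-iodoaniline under Pd(OAc)2/DABCO in DMF, an intramolecular Heck-type arylation of an enamine. Ring B closes as a five-membered ring through the bond C7a–C7b; seen as a carbopalladation the closure is 5-endo-trig on the enamine double bond, which is why the palladacycle path is the more likely one. No stereocenter remains, since the sp3 centre C7a of 9 is lost on tautomerisation. The step needs C–I to react in preference to C3–Br: ligand-free zerovalent palladium adds to an aryl iodide far faster than to an electron-rich aryl bromide, and the ring closure that follows is intramolecular and returns the catalyst quickly. DABCO takes up the hydrogen iodide, and stopping the reaction once 7 is consumed protects the bromide further.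

**Step 6**
Reactants: 10 methyl 2-(3-bromo-7,12-dihydro-6H-pyrido[1,2-a:3,4-b']diindol-13-yl)acetate
Product: 11 methyl 2-(3-bromo-12H-pyrido[1,2-a:3,4-b']diindol-13-yl)acetate
Conditions: DDQ (1.05 equiv.), anhydrous 1,4-dioxane, rt
Reagents that add atoms: none
Why: Quinone dehydrogenation; DDQ abstracts hydride from C7, the methylene on the β-carbon of the ring B indole, to give an N12-stabilised cation that loses the C6 proton, and the new C6=C7 bond completes the indolizine-type 10π unit of rings C and D. One equivalent without water keeps the oxidant off the side-chain methylene, and a quinone does not endanger the C–Br bond.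

**Step 7**
Reactants: 11 methyl 2-(3-bromo-12H-pyrido[1,2-a:3,4-b']diindol-13-yl)acetate
Product: 12 methyl 2-(3-bromo-12H-pyrido[1,2-a:3,4-b']diindol-13-yl)-2-oxoacetate
Conditions: SeO2, 1,4-dioxane (trace H2O), 90 °C
Reagents that add atoms: selenium dioxide, O=[Se]=O
Why: Riley oxidation; the methylene between the ester carbonyl and the electron-rich C13 enolises readily and attacks selenium, and a [2,3]-shift with loss of selenium and water leaves the ketone. The resulting keto group is a vinylogous amide through N5 and should resist further oxidation.

## Compound list

1 | methyl 2-(6-bromo-1H-indol-3-yl)acetate | COC(=O)Cc1c[nH]c2cc(Br)ccc12 | starting material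
2 | tert-butyl 4-bromobutanoate | CC(C)(C)OC(=O)CCCBr | starting material
3 | tert-butyl 4-[6-bromo-3-(2-methoxy-2-oxoethyl)-1H-indol-1-yl]butanoate | COC(=O)Cc1cn(CCCC(=O)OC(C)(C)C)c2cc(Br)ccc12 | intermediate
4 | 4-[6-bromo-3-(2-methoxy-2-oxoethyl)-1H-indol-1-yl]butanoic acid | COC(=O)Cc1cn(CCCC(=O)O)c2cc(Br)ccc12 | intermediate
5 | methyl 2-(3-bromo-9-oxo-6,7,8,9-tetrahydropyrido[1,2-a]indol-10-yl)acetate | COC(=O)Cc1c2ccc(Br)cc2n2CCCC(=O)c12 | intermediate
6 | 2-iodoaniline | Nc1ccccc1I | starting material
7 | methyl 2-{(9E)-3-bromo-9-[(2-iodophenyl)imino]-6,7,8,9-tetrahydropyrido[1,2-a]indol-10-yl}acetate | COC(=O)Cc1c2ccc(Br)cc2n2CCC/C(=N\c3ccccc3I)c12 | intermediate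
8 | methyl 2-{3-bromo-9-[(2-iodophenyl)amino]-6,7-dihydropyrido[1,2-a]indol-10-yl}acetate (enamine tautomer of 7) | COC(=O)Cc1c2ccc(Br)cc2n2CCC=C(Nc3ccccc3I)c12 | intermediate (not isolated)
9 | methyl 2-(3-bromo-7,7a-dihydro-6H-pyrido[1,2-a:3,4-b']diindol-13-yl)acetate (3H-indole tautomer, racemic at C7a) | COC(=O)Cc1c2ccc(Br)cc2n2CCC3c4ccccc4N=C3c12 | intermediate (not isolated)
10 | methyl 2-(3-bromo-7,12-dihydro-6H-pyrido[1,2-a:3,4-b']diindol-13-yl)acetate | COC(=O)Cc1c2ccc(Br)cc2n2CCc3c4ccccc4[nH]c3c12 | intermediate
11 | methyl 2-(3-bromo-12H-pyrido[1,2-a:3,4-b']diindol-13-yl)acetate | COC(=O)Cc1c2ccc(Br)cc2n2ccc3c4ccccc4[nH]c3c12 | intermediate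
12 | methyl 2-(3-bromo-12H-pyrido[1,2-a:3,4-b']diindol-13-yl)-2-oxoacetate | COC(=O)C(=O)c1c2ccc(Br)cc2n2ccc3c4ccccc4[nH]c3c12 | target

## Step count and least certain steps

Total step count: 7. Longest linear sequence: 7 steps (1 to 12); 2 and 6 are used as purchased.

**Step 5 (key step).** Oxidative addition at the C3–Br bond may compete once the iodide is used up or if enamine formation is slow, leading to loss of bromine or oligomerisation. Adventitious water may also hydrolyse the ketimine back to the ketone. Fallback: set out from 5 and form the same C7a–C7b bond by a Fischer indole synthesis, which uses no palladium. Condensation of 5 with phenylhydrazine (EtOH, catalytic AcOH, reflux) should give the hydrazone methyl 2-[3-bromo-9-(2-phenylhydrazinylidene)-6,7,8,9-tetrahydropyrido[1,2-a]indol-10-yl]acetate F1. Heating F1 with HCl in AcOH should bring about the [3,3]-sigmatropic shift through the only possible ene-hydrazine (towards C7a), ring closure and loss of ammonia. The route is rejoined at 10.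

**Step 4.** The condensation may stall, because the carbonyl is a vinylogous amide flanked by the C13 arm and the ortho-iodo aniline is a poor nucleophile. The imine may also hydrolyse during isolation, and titanium-mediated enolisation of the methyl ester is a further possibility. Fallback: set out from 5 and 6 and run condensation and annulation as one domino operation (Pd(OAc)2, DABCO, MgSO4, DMF, 100 °C). Compounds 7 and 8 are then present only in low stationary concentration and are drained by the irreversible cyclisation. No new compound arises (F0); the route is rejoined at 10.

**Step 6.** Over-oxidation is the danger: 11 is more electron-rich than 10, and DDQ may go on to abstract hydride from the side-chain methylene or form adducts. Fallback: set out from 10 and invert the order of the two oxidations. Riley oxidation of 10 (SeO2, 1,4-dioxane, 90 °C) should give methyl 2-(3-bromo-7,12-dihydro-6H-pyrido[1,2-a:3,4-b']diindol-13-yl)-2-oxoacetate F2. Its side chain can no longer be attacked, so DDQ can only dehydrogenate C6–C7. The route is rejoined at 12.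

**Step 7.** Electrophilic attack of selenium on the electron-rich nucleus or oxidative degradation may outrun the methylene oxidation. Fallback: set out from 11 and oxidise through the enolate. Two equivalents of LiN(SiMe3)2 (THF, −78 °C) should deprotonate N12–H and the ester α-carbon, and 2-(phenylsulfonyl)-3-phenyloxaziridine should hydroxylate the enolate to racemic methyl 2-(3-bromo-12H-pyrido[1,2-a:3,4-b']diindol-13-yl)-2-hydroxyacetate F3. MnO2 in CH2Cl2 should then oxidise this activated secondary alcohol to the ketone. The route is rejoined at 12.

**Step 3.** Protonation of the indole at its 3-position in the strong acid may slow the acylation, so that intermolecular acylation or partial cleavage of the methyl ester takes over. Fallback: set out from 4 and close the ring by an intramolecular Vilsmeier–Haack acylation. Amide coupling of 4 with dimethylamine (carbodiimide, HOBt) should give 4-[6-bromo-3-(2-methoxy-2-oxoethyl)-1H-indol-1-yl]-N,N-dimethylbutanamide F4. POCl3 in warm MeCN should convert F4 into a chloroiminium ion that attacks the indole 2-position, and aqueous NaOAc should hydrolyse the cyclic iminium with loss of dimethylamine. The route is rejoined at 5.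

## Further compounds

F1 | step 5 | methyl 2-[3-bromo-9-(2-phenylhydrazinylidene)-6,7,8,9-tetrahydropyrido[1,2-a]indol-10-yl]acetate | COC(=O)Cc1c2ccc(Br)cc2n2CCCC(=NNc3ccccc3)c12
F0 | step 4 | none | none
F2 | step 6 | methyl 2-(3-bromo-7,12-dihydro-6H-pyrido[1,2-a:3,4-b']diindol-13-yl)-2-oxoacetate | COC(=O)C(=O)c1c2ccc(Br)cc2n2CCc3c4ccccc4[nH]c3c12
F3 | step 7 | methyl 2-(3-bromo-12H-pyrido[1,2-a:3,4-b']diindol-13-yl)-2-hydroxyacetate (racemic) | COC(=O)C(O)c1c2ccc(Br)cc2n2ccc3c4ccccc4[nH]c3c12
F4 | step 3 | 4-[6-bromo-3-(2-methoxy-2-oxoethyl)-1H-indol-1-yl]-N,N-dimethylbutanamide | COC(=O)Cc1cn(CCCC(=O)N(C)C)c2cc(Br)ccc12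
A1 | alternative 1 | 1-(4-bromo-2-fluorobenzyl)-9H-pyrido[3,4-b]indole | Fc1cc(Br)ccc1Cc1nccc2c3ccccc3[nH]c12
A2 | alternative 1 | 2-(4-bromo-2-fluorophenyl)-1-(3-ethenyl-1H-indol-2-yl)ethan-1-one O-methyl oxime | CON=C(Cc1ccc(Br)cc1F)c1[nH]c2ccccc2c1C=C
A3 | alternative 1 | 3-bromo-12H-pyrido[1,2-a:3,4-b']diindole | c1c2ccc(Br)cc2n2ccc3c4ccccc4[nH]c3c12
A4 | alternative 2 | methyl 2-[6-bromo-1-(2,2-dimethoxyethyl)-2-(1H-indol-2-yl)-1H-indol-3-yl]-2-oxoacetate | COC(=O)C(=O)c1c2ccc(Br)cc2n(CC(OC)OC)c1-c1cc2ccccc2[nH]1
A5 | alternative 2 | methyl 2-[{5-bromo-2-[(1H-indol-2-yl)ethynyl]phenyl}(2,2-dimethoxyethyl)amino]-2-oxoacetate | COC(=O)C(=O)N(CC(OC)OC)c1cc(Br)ccc1C#Cc1cc2ccccc2[nH]1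
A6 | alternative 3 | methyl 2-(3-bromo-7,12-dihydro-6H-pyrido[1,2-a:3,4-b']diindol-13-yl)-2-oxoacetate | COC(=O)C(=O)c1c2ccc(Br)cc2n2CCc3c4ccccc4[nH]c3c12
A7 | alternative 3 | methyl (3E)-3-[2-(3-bromophenyl)-2,3,4,9-tetrahydro-1H-pyrido[3,4-b]indol-1-ylidene]-2-oxopropanoate | COC(=O)C(=O)/C=C1\c2[nH]c3ccccc3c2CCN1c1cccc(Br)c1
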